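What stands in Thursday's and Saturday's flasks at the end?

| flask | starting complex | incoming ligand | remark | time |
|---|---|---|---|---|
| south-west | 20 mM | 1.8 equiv | run made earlier |  |
| east | 20 mM | 5.5 equiv | run made earlier |  |
| Thursday's | 20 mM | 1.20 equiv |  | 4.0 min |
| Saturday's | 20 mM | 4.00 equiv |  | 4.0 min |

- south-west (time / min: complex with four exchanged / %, complex with one exchanged / %, starting complex / %): 0.200: 3, 9, 93; 0.500: 1, 16, 75; 1.00: 0, 24, 59; 1.50: 1, 21, 47; 2.00: 5, 25, 42; 3.00: 8, 21, 32
- east (time / min: complex with four exchanged / %, complex with one exchanged / %, starting complex / %): 0.200: 2, 21, 69; 0.500: 5, 24, 39; 1.00: 25, 15, 21; 1.50: 43, 7, 11; 2.00: 54, 4, 7; 3.00: 74, 5, 5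

(standard deviation of a reading: 1.5 percentage points)

- which of these holds the largest part of the starting complex at the end of Thursday's (complex with three exchanged / complex with two exchanged / complex with one exchanged / complex with four exchanged / starting complex)
- which of these holds the largest part of the starting complex at the end of Saturday's (complex with three exchanged / complex with two exchanged / complex with one exchanged / complex with four exchanged / starting complex)
- final complex with four exchanged in Saturday's, as a percentage of the starting complex charged

- the earlier runs were read with a standard deviation of 1.5 percentage points
- steps that have been proposed: starting complex + incoming ligand -> leaving ligand + complex with one exchanged; complex with one exchanged + incoming ligand -> leaving ligand + complex with two exchanged; complex with two exchanged + incoming ligand -> leaving ligand + complex with three exchanged; complex with three exchanged + incoming ligand -> leaving ligand + complex with four exchanged; complex with one exchanged + incoming ligand -> over-reaction product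

Every proposed step takes one incoming ligand, so I assume that all the steps speed up and slow down together and that the mixture follows one progress measure. East's reading at 2.00 min, with 7% starting complex left, gives 2.66 on my ligand clock, the natural log of starting complex charged over starting complex left.

Counting the unread middle complexes as 2.5 exchanges each, east has spent 3.07 equiv per complex by then. Saturday's can pay that from its 4.00 equiv. East's first reading has the clock running at 1.86 /min on 5.5 equiv. With ligand falling evenly along the clock, Saturday's needs about 3.75 min, so by 4.0 min I expect a little over east's 54% complex with four exchanged.

On Thursday's, ligand is the limiting reagent: full exchange takes 4 equivalents per complex and the flask has 1.20 equiv. East had spent 1.24 equivalents per complex at 39% starting complex, read as more than its other complexes, even the unread middle ones taken together, so I expect starting complex to stay largest on Thursday's.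

The forecast, holding that “Species composition should therefore follow ligand exposure”, gives starting complex for Thursday's, complex with four exchanged for Saturday's and 50% (38% to 62%).

The flasks give starting complex at 44.6% on Thursday's, and complex with four exchanged at 58.1% on Saturday's.

    starting complex + incoming ligand → leaving ligand + complex with one exchanged (k = 0.310 /M/s)
    complex with one exchanged + incoming ligand → leaving ligand + complex with two exchanged (k = 0.650 /M/s)
    complex with two exchanged + incoming ligand → leaving ligand + complex with three exchanged (k = 0.550 /M/s)
    complex with three exchanged + incoming ligand → leaving ligand + complex with four exchanged (k = 0.470 /M/s)
    complex with one exchanged + incoming ligand → over-reaction product (k = 0.00960 /M/s)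

Saturday's is not at rest at 4.00 min: its clock stands at 2.75, beside east's 2.66, with 21% of its ligand and 6.4% of its starting complex left. The same flask read at 15 min has a clock of 4.41 and 87.4% complex with four exchanged. At 40.0 min, ten times the time, Saturday's clock reads 5.67, ligand is at 2.25% of its charge, over-reaction product has gone from 1.28% to 1.45%, and complex with four exchanged holds 94.9%.

The runs were generated by integration with constants of no real substance, noise included.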